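**Retrosynthetic overview**
1. The target is released last from its hexa-O-benzyl ether, in which the flavanone ring C ketone is held as a spiro-1,3-dithiane: thioketal hydrolysis, then hydrogenolysis, both neutral.
2. The flavone ring C is closed on a biaryl methyl ketone by C-acylation with 2,4-bis(benzyloxy)-6-fluorobenzoyl chloride and fluoride displacement by the diketonate oxygen; the biaryl bond comes from a Suzuki coupling of two ring B units.
3. Key disconnection: the flavanone ring C is cut at C3–C4 and at O1–C8a. This gives the lithiated 1,3-dithiane of 2,4-bis(benzyloxy)-6-fluorobenzaldehyde (C4 as acyl anion, fluorine on C8a) and an (R)-aryl oxirane (O1–C2–C3, stereocentre preset by CBS reduction).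
4. Enabling feature: in ring C the carbonyl carbon C4 sits on ring A and is 1,3-related through C3 to the oxygen-bearing C2 (a beta-aryloxy ketone, i.e. acyl anion plus epoxide). C8a is meta to both ring A oxygens (C5, C7), so a C8a–F bond is not deactivated towards the C2 alkoxide.
5. Ring order: flavanone ring C first (as the thioketal, configurationally locked), flavone ring C second; all four benzene rings come from two purchased building blocks, each used twice.

Key step: step 10

Assumption: 5-fluororesorcinol and 1-(3-bromo-4-hydroxyphenyl)ethanone are taken as commercial; all six phenols are carried as benzyl ethers so that the last two steps run without base.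

**Route**

Step 1
Reactants: 1 5-fluororesorcinol (5-fluorobenzene-1,3-diol)
Product: 2 1,3-bis(benzyloxy)-5-fluorobenzene
Conditions: BnBr (2.2 equiv), K2CO3, DMF, 60 °C
Reagents that add atoms: benzyl bromide, BrCc1ccccc1
Why: Williamson ether synthesis; the carbonate deprotonates both phenols and the phenoxides displace bromide from the benzylic halide.

Step 2
Reactants: 2 1,3-bis(benzyloxy)-5-fluorobenzene
Product: 3 2,4-bis(benzyloxy)-6-fluorobenzaldehyde
Conditions: POCl3, DMF, 0 to 70 °C; then aq NaOAc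
Reagents that add atoms: N,N-dimethylformamide, CN(C)C=O; water, O
Why: Vilsmeier–Haack formylation; the chloroiminium ion should substitute the position next to fluorine (para to one benzyloxy group, ortho to the other), which is less hindered than the position between the two ethers, as 1-halo-3,5-dialkoxybenzenes do, and aqueous acetate hydrolyses the iminium salt.

Step 3
Reactants: 3 2,4-bis(benzyloxy)-6-fluorobenzaldehyde
Product: 4 2-[2,4-bis(benzyloxy)-6-fluorophenyl]-1,3-dithiane
Conditions: HS(CH2)3SH, BF3·OEt2 (cat.), CH2Cl2, 0 to 23 °C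
Reagents that add atoms: propane-1,3-dithiol, SCCCS
Why: Lewis-acid-catalysed dithioacetalisation, which turns the future ring C carbonyl carbon into an acidic S,S-acetal C–H for umpolung.

Step 4
Reactants: 3 2,4-bis(benzyloxy)-6-fluorobenzaldehyde
Product: 5 2,4-bis(benzyloxy)-6-fluorobenzoic acid
Conditions: NaClO2, NaH2PO4, 2-methyl-2-butene, t-BuOH/THF/H2O, 23 °C
Reagents that add atoms: sodium chlorite, [Na+].[O-]Cl=O
Why: Pinnick oxidation; chlorous acid oxidises the aldehyde while 2-methyl-2-butene traps the hypochlorous acid that would otherwise chlorinate the electron-rich ring.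

Step 5
Reactants: 5 2,4-bis(benzyloxy)-6-fluorobenzoic acid
Product: 6 2,4-bis(benzyloxy)-6-fluorobenzoyl chloride
Conditions: (COCl)2, DMF (cat.), CH2Cl2, 0 to 23 °C; used crude
Reagents that add atoms: oxalyl chloride, O=C(Cl)C(Cl)=O
Why: Acid chloride formation through the chloroiminium catalyst made from DMF and oxalyl chloride; the crude chloride is used at once in step 12.

Step 6
Reactants: 7 1-(3-bromo-4-hydroxyphenyl)ethan-1-one
Product: 8 1-[4-(benzyloxy)-3-bromophenyl]ethan-1-one
Conditions: BnBr, K2CO3, acetone, reflux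
Reagents that add atoms: benzyl bromide, BrCc1ccccc1
Why: Williamson ether synthesis on the acidic para-acyl phenol.

Step 7
Reactants: 8 1-[4-(benzyloxy)-3-bromophenyl]ethan-1-one
Product: 9 2-bromo-1-[4-(benzyloxy)-3-bromophenyl]ethan-1-one
Conditions: CuBr2 (2.0 equiv), EtOAc/CHCl3, reflux
Reagents that add atoms: copper dibromide, Br[Cu]Br
Why: alpha-Bromination of the aryl methyl ketone through its enol with CuBr2, which is selective for the side chain over the acyl-deactivated ring.

Step 8
Reactants: 9 2-bromo-1-[4-(benzyloxy)-3-bromophenyl]ethan-1-one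
Product: 11 (2R)-2-[4-(benzyloxy)-3-bromophenyl]oxirane, via bromohydrin 10 (not isolated)
Conditions: (R)-2-methyl-CBS-oxazaborolidine (10 mol %), BH3·SMe2, THF, 0 °C; then MeOH; then 2 M aq NaOH, 23 °C
Reagents that add atoms: none
Why: Corey–Bakshi–Shibata reduction; the (R)-oxazaborolidine–borane complex binds the ketone with the aryl group in the large-substituent position and delivers hydride to one face, which should set the (R)-carbinol of 10 (the facial sense that gives (S)-1-arylethanols from aryl methyl ketones), and hydroxide then closes the epoxide by intramolecular SN2 at CH2 without touching the stereocentre.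

Step 9
Reactants: 8 1-[4-(benzyloxy)-3-bromophenyl]ethan-1-one
Product: 12 1-[4-(benzyloxy)-3-(4,4,5,5-tetramethyl-1,3,2-dioxaborolan-2-yl)phenyl]ethan-1-one
Conditions: B2pin2, Pd(dppf)Cl2 (3 mol %), KOAc, 1,4-dioxane, 90 °C
Reagents that add atoms: bis(pinacolato)diboron, CC1(C)OB(OC1(C)C)B1OC(C)(C)C(C)(C)O1
Why: Miyaura borylation; oxidative addition of the aryl bromide, acetate-assisted transmetalation with the diboron reagent and reductive elimination, with a base too weak to disturb the ketone or the new boronate.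

Step 10
Reactants: 4 2-[2,4-bis(benzyloxy)-6-fluorophenyl]-1,3-dithiane; 11 (2R)-2-[4-(benzyloxy)-3-bromophenyl]oxirane
Product: 14 (2S)-5,7-bis(benzyloxy)-2-[4-(benzyloxy)-3-bromophenyl]spiro[chromane-4,2'-[1,3]dithiane], via lithium alkoxide 13 (not isolated)
Conditions: 4 (1.1 equiv), n-BuLi (1.05 equiv), THF, −78 to −30 °C; then 11, −30 to 23 °C; then KOt-Bu (1.0 equiv), DMPU, 65 °C
Reagents that add atoms: none
Why: n-BuLi removes the dithiane C–H of 4 to give a 2-aryl-2-lithio-1,3-dithiane (an acyl-anion equivalent of the ring C carbonyl carbon) that opens epoxide 11 by SN2 attack at its CH2 terminus, and the benzylic alkoxide 13 so released displaces the ortho fluoride of ring A by intramolecular SNAr (addition–elimination, fluoride leaving as its potassium salt). The closest known reaction types are the opening of terminal aryl oxiranes by lithiated 2-aryl-1,3-dithianes and the base-mediated cyclisation of 3-(2-fluorophenyl)propan-1-olates to chromans, here run in one flask. Ring C is closed as a six-membered ring by ipso attack of oxygen on the fluorine-bearing carbon (6-exo with respect to the C–F bond that breaks), after the intermolecular C–C bond formation and helped by the quaternary dithiane carbon in the tether. No stereocentre is created: the benzylic C–O and C–H bonds of the epoxide are never broken, so the (2R)-oxirane is carried with retention into the (2S)-flavan carbon (the descriptor changes only through CIP priorities), and the thioketal leaves no carbonyl through which this centre could epimerise in base. The step needs attack at CH2 and not at the benzylic carbon, secured by the bulk of the tertiary dithianyl anion, the absence of acid and the meta bromine that tempers the donor ring; it needs deprotonation at the dithiane and not on ring A, secured by the higher acidity of the S,S-acetal C–H and equilibration at −30 °C; and it needs fluoride displacement on an ether-bearing ring, possible because both benzyloxy groups are meta to the C–F carbon and act there as inductive acceptors.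

Step 11
Reactants: 14 (2S)-5,7-bis(benzyloxy)-2-[4-(benzyloxy)-3-bromophenyl]spiro[chromane-4,2'-[1,3]dithiane]; 12 1-[4-(benzyloxy)-3-(4,4,5,5-tetramethyl-1,3,2-dioxaborolan-2-yl)phenyl]ethan-1-one
Product: 15 1-[4-(benzyloxy)-3-{2-(benzyloxy)-5-[(2S)-5,7-bis(benzyloxy)spiro[chromane-4,2'-[1,3]dithian]-2-yl]phenyl}phenyl]ethan-1-one
Conditions: Pd(OAc)2 (5 mol %), SPhos (10 mol %), K3PO4, toluene/H2O, 90 °C
Reagents that add atoms: none
Why: Suzuki–Miyaura coupling; the electron-rich biarylphosphine supports oxidative addition and transmetalation at two ortho-alkoxy positions, and because the flavan half carries no enolisable ketone the base cannot open ring C or racemise C2.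

Step 12
Reactants: 15 1-[4-(benzyloxy)-3-{2-(benzyloxy)-5-[(2S)-5,7-bis(benzyloxy)spiro[chromane-4,2'-[1,3]dithian]-2-yl]phenyl}phenyl]ethan-1-one; 6 2,4-bis(benzyloxy)-6-fluorobenzoyl chloride
Product: 17 5,7-bis(benzyloxy)-2-[4-(benzyloxy)-3-{2-(benzyloxy)-5-[(2S)-5,7-bis(benzyloxy)spiro[chromane-4,2'-[1,3]dithian]-2-yl]phenyl}phenyl]-4H-chromen-4-one, via 1,3-diketone 16 (not isolated)
Conditions: LiN(SiMe3)2 (2.1 equiv), THF, −78 °C; then 6, −78 to 0 °C; then DMF, 90 °C
Reagents that add atoms: none
Why: Claisen-type C-acylation of the lithium enolate of 15 by acid chloride 6 (the second equivalent of base deprotonates the diketone), then intramolecular SNAr of the diketonate oxygen on the fluorine-bearing carbon ortho to the aroyl group, the known route from 1-(2-fluoroaryl)-1,3-diketones to flavones; the thioketal-masked flavan half has no acidic site and no new stereocentre arises.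

Step 13
Reactants: 17 5,7-bis(benzyloxy)-2-[4-(benzyloxy)-3-{2-(benzyloxy)-5-[(2S)-5,7-bis(benzyloxy)spiro[chromane-4,2'-[1,3]dithian]-2-yl]phenyl}phenyl]-4H-chromen-4-one
Product: 18 (2S)-5,7-bis(benzyloxy)-2-[4-(benzyloxy)-3-{2-(benzyloxy)-5-[5,7-bis(benzyloxy)-4-oxo-4H-chromen-2-yl]phenyl}phenyl]chroman-4-one
Conditions: MeI (excess), CaCO3, MeCN/H2O (9:1), 50 °C
Reagents that add atoms: water, O
Why: Alkylative dithiane hydrolysis; S-methylation gives a sulfonium ion that opens to a thionium ion stabilised by ring A, water adds and the second sulfur leaves after methylation, and the neutral buffered medium should leave the C2 stereocentre, now beta to a ketone, untouched.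

Step 14
Reactants: 18 (2S)-5,7-bis(benzyloxy)-2-[4-(benzyloxy)-3-{2-(benzyloxy)-5-[5,7-bis(benzyloxy)-4-oxo-4H-chromen-2-yl]phenyl}phenyl]chroman-4-one
Product: 19 (2S)-2-{3-[5-(5,7-dihydroxy-4-oxo-4H-chromen-2-yl)-2-hydroxyphenyl]-4-hydroxyphenyl}-5,7-dihydroxychroman-4-one (CNP0184920.1)
Conditions: H2 (1 atm), Pd/C (10 wt %), THF/MeOH, 23 °C
Reagents that add atoms: none
Why: Catalytic hydrogenolysis of the six benzyl ethers on Pd/C under neutral conditions, which avoids the base-induced ring opening that racemises flavanones; the stereocentre is not involved.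

**Compound list**
1 | 5-fluororesorcinol | Oc1cc(O)cc(F)c1 | starting material
2 | 1,3-bis(benzyloxy)-5-fluorobenzene | Fc1cc(OCc2ccccc2)cc(OCc2ccccc2)c1 | intermediate
3 | 2,4-bis(benzyloxy)-6-fluorobenzaldehyde | O=Cc1c(F)cc(OCc2ccccc2)cc1OCc1ccccc1 | intermediate
4 | 2-[2,4-bis(benzyloxy)-6-fluorophenyl]-1,3-dithiane | Fc1cc(OCc2ccccc2)cc(OCc2ccccc2)c1C1SCCCS1 | intermediate
5 | 2,4-bis(benzyloxy)-6-fluorobenzoic acid | OC(=O)c1c(F)cc(OCc2ccccc2)cc1OCc1ccccc1 | intermediate
6 | 2,4-bis(benzyloxy)-6-fluorobenzoyl chloride | ClC(=O)c1c(F)cc(OCc2ccccc2)cc1OCc1ccccc1 | intermediate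
7 | 1-(3-bromo-4-hydroxyphenyl)ethan-1-one | CC(=O)c1ccc(O)c(Br)c1 | starting material
8 | 1-[4-(benzyloxy)-3-bromophenyl]ethan-1-one | CC(=O)c1ccc(OCc2ccccc2)c(Br)c1 | intermediate
9 | 2-bromo-1-[4-(benzyloxy)-3-bromophenyl]ethan-1-one | BrCC(=O)c1ccc(OCc2ccccc2)c(Br)c1 | intermediate
10 | (1R)-2-bromo-1-[4-(benzyloxy)-3-bromophenyl]ethan-1-ol (bromohydrin, not isolated) | BrC[C@@H](c1ccc(OCc2ccccc2)c(Br)c1)O | intermediate
11 | (2R)-2-[4-(benzyloxy)-3-bromophenyl]oxirane | C1[C@@H](c2ccc(OCc3ccccc3)c(Br)c2)O1 | intermediate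
12 | 1-[4-(benzyloxy)-3-(4,4,5,5-tetramethyl-1,3,2-dioxaborolan-2-yl)phenyl]ethan-1-one | CC(=O)c1ccc(OCc2ccccc2)c(B2OC(C)(C)C(C)(C)O2)c1 | intermediate
13 | lithium (1S)-1-[4-(benzyloxy)-3-bromophenyl]-2-{2-[2,4-bis(benzyloxy)-6-fluorophenyl]-1,3-dithian-2-yl}ethan-1-olate (not isolated) | C1CSC(SC1)(c1c(F)cc(OCc2ccccc2)cc1OCc1ccccc1)C[C@@H](c1ccc(OCc2ccccc2)c(Br)c1)[O-].[Li+] | intermediate
14 | (2S)-5,7-bis(benzyloxy)-2-[4-(benzyloxy)-3-bromophenyl]spiro[chromane-4,2'-[1,3]dithiane] | C1CSC2(SC1)C[C@@H](c1ccc(OCc3ccccc3)c(Br)c1)Oc1cc(OCc3ccccc3)cc(OCc3ccccc3)c12 | intermediate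
15 | 1-[4-(benzyloxy)-3-{2-(benzyloxy)-5-[(2S)-5,7-bis(benzyloxy)spiro[chromane-4,2'-[1,3]dithian]-2-yl]phenyl}phenyl]ethan-1-one | C1CSC2(SC1)C[C@@H](c1ccc(OCc3ccccc3)c(-c3cc(C(C)=O)ccc3OCc3ccccc3)c1)Oc1cc(OCc3ccccc3)cc(OCc3ccccc3)c12 | intermediate
16 | 1-[2,4-bis(benzyloxy)-6-fluorophenyl]-3-[4-(benzyloxy)-3-{2-(benzyloxy)-5-[(2S)-5,7-bis(benzyloxy)spiro[chromane-4,2'-[1,3]dithian]-2-yl]phenyl}phenyl]propane-1,3-dione (formed as its lithium enolate, not isolated) | C1CSC2(SC1)C[C@@H](c1ccc(OCc3ccccc3)c(-c3cc(C(=O)CC(=O)c4c(F)cc(OCc5ccccc5)cc4OCc4ccccc4)ccc3OCc3ccccc3)c1)Oc1cc(OCc3ccccc3)cc(OCc3ccccc3)c12 | intermediate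
17 | 5,7-bis(benzyloxy)-2-[4-(benzyloxy)-3-{2-(benzyloxy)-5-[(2S)-5,7-bis(benzyloxy)spiro[chromane-4,2'-[1,3]dithian]-2-yl]phenyl}phenyl]-4H-chromen-4-one | C1CSC2(SC1)C[C@@H](c1ccc(OCc3ccccc3)c(-c3cc(-c4cc(=O)c5c(OCc6ccccc6)cc(OCc6ccccc6)cc5o4)ccc3OCc3ccccc3)c1)Oc1cc(OCc3ccccc3)cc(OCc3ccccc3)c12 | intermediate
18 | (2S)-5,7-bis(benzyloxy)-2-[4-(benzyloxy)-3-{2-(benzyloxy)-5-[5,7-bis(benzyloxy)-4-oxo-4H-chromen-2-yl]phenyl}phenyl]chroman-4-one | O=C1C[C@@H](c2ccc(OCc3ccccc3)c(-c3cc(-c4cc(=O)c5c(OCc6ccccc6)cc(OCc6ccccc6)cc5o4)ccc3OCc3ccccc3)c2)Oc2cc(OCc3ccccc3)cc(OCc3ccccc3)c21 | intermediate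
19 | (2S)-2-{3-[5-(5,7-dihydroxy-4-oxo-4H-chromen-2-yl)-2-hydroxyphenyl]-4-hydroxyphenyl}-5,7-dihydroxychroman-4-one | O=C1C[C@@H](c2ccc(O)c(-c3cc(-c4cc(=O)c5c(O)cc(O)cc5o4)ccc3O)c2)Oc2cc(O)cc(O)c21 | target

**Step count**
Total steps: 14.
Longest linear sequence: 8 steps (steps 6, 7, 8, 10, 11, 12, 13, 14 from compound 7; equally steps 1, 2, 3, 10, 11, 12, 13, 14 from compound 1).

**Steps most likely to fail**

Step 10. Three processes may defeat it.
- Ring A may be metalated next to fluorine instead of the dithiane carbon, with later loss of lithium fluoride.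
- The electron-rich oxirane may be attacked at the benzylic carbon or rearranged by the lithium cation.
- Fluoride displacement may be so slow that base-induced aryne formation at the aryl bromide overtakes ring closure.

The fallback closes ring C at O1–C2 by known chemistry; it sets out from 3 and 9 and comes back at 14. The fluoride of aldehyde 3, activated by the ortho formyl group, is displaced with 2-(methylsulfonyl)ethanol and NaH in DMF, the adduct losing methyl vinyl sulfone, to give 2,4-bis(benzyloxy)-6-hydroxybenzaldehyde F1. Thioacetalisation as in step 3 gives 2-[2,4-bis(benzyloxy)-6-hydroxyphenyl]-1,3-dithiane F2. Bromo ketone 9 is reduced with (S)-2-methyl-CBS-oxazaborolidine and BH3·SMe2 to (1S)-2-bromo-1-[4-(benzyloxy)-3-bromophenyl]ethan-1-ol F3 and closed with NaOH to (2S)-2-[4-(benzyloxy)-3-bromophenyl]oxirane F4. The dianion of F2 (2 equiv n-BuLi, THF) opens F4 at CH2 to give 3,5-bis(benzyloxy)-2-{2-[(2R)-2-[4-(benzyloxy)-3-bromophenyl]-2-hydroxyethyl]-1,3-dithian-2-yl}phenol F5. A Mitsunobu ring closure (PPh3, diisopropyl azodicarboxylate, THF, 0 °C) then forms the O1–C2 bond with inversion, (R) to (S), and gives 14.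

Step 12. The lithium enolate may be acylated at oxygen or twice by the hindered acid chloride, and the lithium diketonate may close slowly. The fallback sets out from 15 and 3 and comes back at 16. The lithium enolate of 15 (LiN(i-Pr)2, THF, −78 °C) adds to aldehyde 3 in an aldol addition to give 1-[4-(benzyloxy)-3-{2-(benzyloxy)-5-[(2S)-5,7-bis(benzyloxy)spiro[chromane-4,2'-[1,3]dithian]-2-yl]phenyl}phenyl]-3-[2,4-bis(benzyloxy)-6-fluorophenyl]-3-hydroxypropan-1-one F6 as a mixture of carbinol epimers. Swern oxidation gives the isolated diketone 16, which is closed to 17 with K2CO3 in DMF at 90 °C.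

Step 14. Over-reduction may occur (hydrogenolysis of the benzylic C2–O1 bond of the flavanone, saturation of the flavone C2=C3 bond), or sulfur traces from step 13 may stop the catalyst. The fallback replaces reduction by Lewis-acid dealkylation; it sets out from 18 and comes back at 19. BCl3 with pentamethylbenzene as benzyl-cation scavenger in CH2Cl2 at −78 °C cleaves the six benzyl ethers, the two chelated 5-O-benzyl groups first, and no new compound is made (F0).

**Further compounds**
F1 | step 10 | 2,4-bis(benzyloxy)-6-hydroxybenzaldehyde | O=Cc1c(O)cc(OCc2ccccc2)cc1OCc1ccccc1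
F2 | step 10 | 2-[2,4-bis(benzyloxy)-6-hydroxyphenyl]-1,3-dithiane | Oc1cc(OCc2ccccc2)cc(OCc2ccccc2)c1C1SCCCS1
F3 | step 10 | (1S)-2-bromo-1-[4-(benzyloxy)-3-bromophenyl]ethan-1-ol | BrC[C@H](c1ccc(OCc2ccccc2)c(Br)c1)O
F4 | step 10 | (2S)-2-[4-(benzyloxy)-3-bromophenyl]oxirane | C1[C@H](c2ccc(OCc3ccccc3)c(Br)c2)O1
F5 | step 10 | 3,5-bis(benzyloxy)-2-{2-[(2R)-2-[4-(benzyloxy)-3-bromophenyl]-2-hydroxyethyl]-1,3-dithian-2-yl}phenol | Oc1cc(OCc2ccccc2)cc(OCc2ccccc2)c1C1(C[C@@H](O)c2ccc(OCc3ccccc3)c(Br)c2)SCCCS1
F6 | step 12 | 1-[4-(benzyloxy)-3-{2-(benzyloxy)-5-[(2S)-5,7-bis(benzyloxy)spiro[chromane-4,2'-[1,3]dithian]-2-yl]phenyl}phenyl]-3-[2,4-bis(benzyloxy)-6-fluorophenyl]-3-hydroxypropan-1-one | C1CSC2(SC1)C[C@@H](c1ccc(OCc3ccccc3)c(-c3cc(C(=O)CC(O)c4c(F)cc(OCc5ccccc5)cc4OCc4ccccc4)ccc3OCc3ccccc3)c1)Oc1cc(OCc3ccccc3)cc(OCc3ccccc3)c12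
F0 | step 14 | none | none
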